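The numbers in the tables stem from a simulated flask for an exercise; scatter was added.

**Minutes of the meeting on the flask.** The meeting began from a one-step world. In that world partner turns left-handed substrate into left-handed product, so left-handed product ends at half of the substrate charged, and the question is how fast it gets there.

| flask | left-handed substrate | right-handed substrate | partner | precatalyst | added ligand | remark | time |
|---|---|---|---|---|---|---|---|
| oak | 0.13 M | 0.13 M | 0.44 M | 5 mM | 10 mM | run made earlier |  |
| larch | 0.30 M | 0.30 M | 0.44 M | 5 mM | 10 mM | run made earlier |  |
| flask | 0.20 M | 0.20 M | 0.440 M | 5.0 mM | 10 mM |  | 40 min |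

- oak (time / min: left-handed product / %, left-handed substrate / %): 10.0: 13.7, 35.8; 20.0: 23.0, 27.5; 30.0: 28.7, 20.6; 40.0: 34.5, 16.9; 50.0: 38.6, 12.9
- larch (time / min: left-handed product / %, left-handed substrate / %): 10.0: 13.0, 36.5; 20.0: 21.1, 29.5; 30.0: 26.8, 23.6; 40.0: 30.4, 20.1; 50.0: 33.3, 16.5

(readings scatter by 0.5 percentage points)

- partner is single-handed; left-handed substrate and right-handed substrate are mirror images of each other, charged as a racemate, each of them at the stated concentration
- the handed part of partner does not stay in what it makes, so the products of the two hands are mirror images too

* amount of left-handed product in percent of the left-handed substrate and right-handed substrate together charged, at 2.0 min, 10 min and 40 min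

The first speaker read the runs. At 40.0 min, left-handed substrate plus left-handed product is 51.4% in oak and 50.5% in larch. Both sums stand near that half. At 40.0 min, larch shows less left-handed product than oak.

The forecaster then gave 3.3%, 13.5% and 32.4%, on this ground: “The flask sits between the two runs”.

I proposed a cheap tool, the charge place: the share of the way from oak's substrate charge to larch's at which the flask's charge lies, here 0.412. Partner, precatalyst and added ligand are charged alike in the three flasks. I therefore took each flask reading to lie that share of the way from the oak reading to the larch reading.

This gave me 13.4% at 10 min and 32.8% at 40 min. No reading stands at 2.0 min. There I used a pseudo-first-order fall of left-handed substrate, with partner held at its charge, and got 3.03%. That is lower than the forecast. At 40 min, my figure and the forecast are 0.40 percentage points apart, and a reading scatters by 0.5 points.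

The flask gives 3.22%, 13.4% and 32.9%.

    partner + left-handed substrate → left-handed product (k = 0.0770 M⁻¹ min⁻¹)
    partner + precatalyst → racemization catalyst + spent reagent (k = 0.260 M⁻¹ min⁻¹)
    left-handed substrate + racemization catalyst ⇌ right-handed substrate + racemization catalyst, rate k3*[racemization catalyst]*[left-handed substrate] forward; the back reaction follows from the equilibrium constant (k = 2.00 M⁻¹ min⁻¹)
    racemization catalyst + added ligand ⇌ idle complex (K = 3900 M⁻¹, k = 30.0 M⁻¹ min⁻¹)
    partner + right-handed substrate → right-handed product (k = 0.00790 M⁻¹ min⁻¹)

At 40.0 min, the flask holds left-handed substrate at 36% of its charge and partner at 64% of its charge. The charge place, put on the oak and larch readings at 20.0 min, gives 22.2%. The flask then holds 22.2% left-handed product.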